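The number to carry is 0.678, the rate constant of the second addition of Jb over that of the first, at 50 °C: this selectivity factor says that, at equal amounts of free Ja and Je, Jb adds to Ja faster than to Je.

    Jb → Jh (k1 = 4.49 × 10⁻⁶ s⁻¹, Ea1 = 101 kJ mol⁻¹)
    Ja + Jc ⇌ Jg, settled at all times (K2 = 730 L mol⁻¹, ΔH2 = −14.0 kJ mol⁻¹)
    Jb + Je → Jf + Jc (k3 = 0.00606 L mol⁻¹ s⁻¹, Ea3 = 74.0 kJ mol⁻¹)
    Ja + Jb → Je + Jc (k4 = 0.00894 L mol⁻¹ s⁻¹, Ea4 = 63.0 kJ mol⁻¹)
    Jc → Jd (k5 = 0.00863 s⁻¹, Ea5 = 82.0 kJ mol⁻¹)
    (constants at 50 °C)

| flask | Ja | Jb | temperature | time |
|---|---|---|---|---|
| red | 0.39 M | 0.468 M | 80 °C | 3.0 min |
| teal | 0.39 M | 0.468 M | 65 °C | 3.0 min |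
| green | 0.39 M | 0.468 M | 50 °C | 3.0 min |

- what is said of Jc includes Jg
- the constants hold at 50 °C; other temperatures follow from the activation energies and enthalpies

1. the flask that comes out highest in amount of Je, in percent of the Ja charged, or "all alike" when all lie within 1.5 percentage points (red / teal / green / all alike)
2. Je at the end, in percent of the Ja charged, red
3. Je at the end, in percent of the Ja charged, teal
4. Je at the end, in percent of the Ja charged, green

Je is made by the step from Ja and Jb and used by the step from Je and Jb. Both rates carry Jb, so in their quotient Jb and time cancel: made over used is free Ja over Je, divided by the factor, and Je peaks where that equals 1. The loss of Jb to Jh is dropped, because in green 4.49 × 10⁻⁶ s⁻¹ is far slower than 0.00349 s⁻¹, the first addition per Jb at the start.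

Each Je releases one Jc and each Jf two, and in green at the start Jc sits on Ja as Jg, because the balance constant times the Ja charge, 285, is far above 1. In fractions of the Ja charged, this reckoning therefore has Ja + 2·Je + 3·Jf = 1, for as long as Jc is taken to be neither free nor lost to Jd. Measured on a clock that runs at the rate constant of the first addition times Jb, Je grows by Ja minus the factor times Je, while free Ja falls by 2·Ja plus the factor times Je. This linear pair has, for green, a damping constant 1.34, and with its ringing set aside as an approximation, Je follows the clock times exp(−damping × clock).

The first way to green uses the factor alone: the peak height is exp(−1) over the damping constant, 27.5%. The second uses the charge and the time: with Jb held at its charge, the clock reads 0.753 and gives 27.5%. Both numbers share the factor, so their agreement is no independent check: it says that in green the clock at the asked time stands close to the clock of the reckoned peak, 0.746.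

For the hotter flasks, the factor grows to 0.807 in teal and 0.960 in red, taking teal's temperature factors as the square root of red's. Green has the lowest factor, so this reckoning gives green the highest peak. Here the two ways part: for teal the peak formula gives 26.2% and the clock 11.7%, for red the peak formula gives 24.9% and the clock 0.156%, and this reckoning expects each end value between its pair. The clock is the one expected to cheat, since it holds Jb at its charge and keeps Jc bound, although from green to red the loss of Jc speeds up by a factor of 13 against 7.3 for the first addition.

The forecast gave 12.3% for red, 20.5% for teal and 26.6% for green, hence green, noting that “Each Je made also locks away one more Ja until Jc decays.” Its teal and red fall between the pairs reckoned here, and its green stands below the peak reckoned here.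

The simulation gives 12.2% for red, 20.0% for teal and 26.6% for green, so green comes out highest, as forecast. Green at 3.00 min holds free Ja 26.1% against Je 26.6%, and that quotient over the factor is 1.45, so Je is still made faster than it is used. In teal at 3.00 min the rate of making Je over that of using it reads 0.373, so Je there is made slower than it is used. Teal read at 12 min holds free Ja 8.67% and Je 11.4%, and its quotient over the factor is 0.942.

All constants are those of an exercise; the run is a simulation.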